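(The data were generated by integration with constants of no real substance; scatter was added.)

Slowness comes early in the ash, oak and cedar runs, and two people read it differently.

| setting | ash | oak | cedar | larch |
|---|---|---|---|---|
| substrate | 0.250 M | 0.250 M | 0.500 M | 0.750 M |
| partner | 0.500 M | 1.50 M | 0.500 M | 1.00 M |
| time |  |  |  | 7.4 h |

| run | time / h | [target] / M |
|---|---|---|
| ash run | 0.93 | 0.0809 |
| ash run | 1.9 | 0.1128 |
| ash run | 2.8 | 0.1337 |
| ash run | 3.7 | 0.1440 |
| ash run | 4.6 | 0.1541 |
| ash run | 5.5 | 0.1580 |
| ash run | 6.5 | 0.1644 |
| ash run | 7.4 | 0.1662 |
| oak run | 0.93 | 0.2210 |
| oak run | 1.9 | 0.2320 |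
| oak run | 2.8 | 0.2346 |
| oak run | 3.7 | 0.2338 |
| oak run | 4.6 | 0.2319 |
| oak run | 5.5 | 0.2324 |
| oak run | 6.5 | 0.2335 |
| oak run | 7.4 | 0.2307 |
| cedar run | 0.93 | 0.1410 |
| cedar run | 1.9 | 0.1950 |
| cedar run | 2.8 | 0.2212 |
| cedar run | 3.7 | 0.2398 |
| cedar run | 4.6 | 0.2506 |
| cedar run | 5.5 | 0.2620 |
| cedar run | 6.5 | 0.2683 |
| cedar run | 7.4 | 0.2722 |

(scatter of a reading: 8 × 10⁻⁴ M)

- Overall: substrate + partner -> target.
- Constant volume, constant temperature.
- An order is taken over about fifteen percent of the charge, up and down.

1. the exponent of [partner] in the starting rate at the charge of the ash run (at the point where two percent of the substrate have become target)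
2. the exponent of [substrate] in the starting rate at the charge of the ash run (at the point where two percent of the substrate have become target) (one fixed amount of target, the same in the runs compared)
3. target in the larch run at 7.4 h, as a share of the substrate charged

The first person holds that the reaction nears an equilibrium, so target over substrate left times partner left, both from the charge balance, should end at one constant. At the last reading this quotient is 5.94 L mol⁻¹ in ash and 5.25 L mol⁻¹ in cedar, which share a partner charge, but it is higher in oak, at 9.42 L mol⁻¹.

The second person holds that partner fades. The rate goes as substrate times partner squared, and partner falls as its charge over one plus fade times time. Then time divided by the logarithm of substrate charged over substrate left (charge less target) is straight in time. Its inverse at zero time is the start constant, and slope over intercept is the fade.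

I side with the second and use the first and last readings. Ash gives a start constant of 0.572 h⁻¹ and a fade of 0.388 h⁻¹. Cedar gives 0.538 h⁻¹ and 0.550 h⁻¹. From these two starts I read a substrate order of 0.912.

Per molar partner charged, the fade is larger in cedar than in ash, growing by 1.29 L² mol⁻² h⁻¹ per molar substrate. Extended to no substrate, this leaves 0.454 L mol⁻¹ h⁻¹, the self-fade: the fade per molar partner with no substrate present.

With these, oak's first reading gives a partner order of 1.94. The larch flask has a fade of 1.42 h⁻¹ and a start constant per squared molar partner of 2.22 L² mol⁻² h⁻¹, so I expect 76.0% of its substrate as target at the asked time.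

The forecast gives a partner order of 1.6 (1.2 to 2), a substrate order of 1 (0.8 to 1.2) and 75% (69% to 81%) for the larch flask, this last figure from an end constant of the first person's kind, and it says “so the partner order is above one”; its partner order differs from mine.

The simulation gives a partner order of 1.9, a substrate order of 1.0 and 76.8% for the larch flask.

    substrate + partner → target (0.1800 L mol⁻¹ h⁻¹)
    substrate + 2 partner → target + partner (2.012 L² mol⁻² h⁻¹)
    target + partner → side product (0.02347 L mol⁻¹ h⁻¹)
    2 partner → lost reagent (0.2293 L mol⁻¹ h⁻¹)

The scheme has no step that runs back, and its last step loses partner, as the second person held. In the larch flask the self-fade, as I read it, gives a partner half-life of 2.20 h, so 3.36 such spans pass by the asked time. Setting it to zero in my reckoning gives 86.7%. The main reason for the larch shortfall is the turning of two partner into lost reagent: without that step the larch flask gives 89.6% instead of 76.8%, a gain of 13 percentage points, which is 55% of what is missing.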